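**Plan**

- Retrosynthesis first removes the ring A decoration: the C6 prenyl group (cross-metathesis on a C6 allyl group delivered by a 5-O-allyl Claisen shift), the C8–O bond (persulfate hydroxylation para to the 5-hydroxyl) and the C2=C3 unsaturation (dehydration of a 3-hydroxychroman-4-one).
- The central cut is C3–C4 of ring C. C4 (the ketone) and the aryl-bearing C3 are both former carbonyl carbons, the ring A aldehyde and the ring B aryl ketone, held together by the O1–C2 ether; turning the aldehyde into an acyl anion equivalent lets them be joined.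
- A last cut at O1–C2 gives a salicylaldehyde and a phenacyl bromide.
- Forward: rings A and B are bought, the ether tether is made (steps 1–2), ring C closes by a carbene-catalysed benzoin reaction (step 3) and is dehydrated to the chromone (step 4). Ring A is then adjusted in the order 5-O-demethylation, C8 hydroxylation, 8-O-MOM, 5-O-allylation, Claisen shift to C6, cross-metathesis, MOM removal.
- Stereochemistry: the target is achiral. The C3 carbinol centre made in step 3 is racemic and is erased in step 4; the prenyl olefin has no geometric isomers.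

Key step: step 3

Remark: the hydrogen bond between the 5-hydroxyl and the C4 carbonyl is assumed to differentiate the 5- and 8-oxygens in steps 5, 7 and 8.

**Route**

Step 1
Reactants: 1 1-(2,4,5-trimethoxyphenyl)ethanone
Product: 2 2-bromo-1-(2,4,5-trimethoxyphenyl)ethanone
Conditions: CuBr2 (2.1 equiv), EtOAc/CHCl3 (1:1), reflux
Reagents that add atoms: copper dibromide (CuBr2), [Cu+2].[Br-].[Br-]
Why: King α-bromination of an aryl methyl ketone; CuBr2 brominates the enolised ketone and releases no free electrophilic bromine, so the activated trimethoxyphenyl ring should stay unbrominated.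

Step 2
Reactants: 3 2-hydroxy-4,6-dimethoxybenzaldehyde; 2 2-bromo-1-(2,4,5-trimethoxyphenyl)ethanone
Product: 4 2,4-dimethoxy-6-[2-oxo-2-(2,4,5-trimethoxyphenyl)ethoxy]benzaldehyde
Conditions: K2CO3 (1.5 equiv), DMF, 20 °C
Reagents that add atoms: none
Why: Williamson ether synthesis by SN2 attack of the phenoxide on the very reactive phenacyl bromide; a carbonate base at room temperature should keep the product from aldol closure to a benzofuran.

Step 3
Reactants: 4 2,4-dimethoxy-6-[2-oxo-2-(2,4,5-trimethoxyphenyl)ethoxy]benzaldehyde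
Product: 5 racemic 3-hydroxy-5,7-dimethoxy-3-(2,4,5-trimethoxyphenyl)chroman-4-one
Conditions: 2-(pentafluorophenyl)-6,7-dihydro-5H-pyrrolo[2,1-c][1,2,4]triazol-2-ium tetrafluoroborate (15 mol %), Et3N (15 mol %), THF, 40 °C, argon
Reagents that add atoms: none
Why: The triazolylidene freed by the amine adds to the aldehyde of 4, proton transfer gives the Breslow enaminol, and this acyl anion equivalent attacks the tethered aryl ketone carbonyl to form C3–C4, after which the adduct collapses to release the carbene and the tertiary ketol 5. The closest known reaction type is the carbene-catalysed intramolecular crossed aldehyde–ketone benzoin reaction that converts 2-(2-oxoalkoxy)benzaldehydes into 3-hydroxychroman-4-ones. Ring C closes in a 6-exo-trig mode on the ketone carbonyl. The new carbinol centre C3 is formed racemic under the achiral catalyst, which suffices because step 4 removes it. The step needs the aldehyde as sole acyl donor and the ketone as sole acceptor, and it must outrun aldehyde homo-benzoin coupling and base-induced aldol closure of the phenacyl methylene onto the aldehyde; a ketone cannot form a Breslow intermediate, the O1–C2 tether places only the ketone within reach of the enaminol, and the weak amine base keeps the methylene from enolising.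

Step 4
Reactants: 5 racemic 3-hydroxy-5,7-dimethoxy-3-(2,4,5-trimethoxyphenyl)chroman-4-one
Product: 7 5,7-dimethoxy-3-(2,4,5-trimethoxyphenyl)-4H-chromen-4-one, via chlorosulfite ester 6 (not isolated)
Conditions: SOCl2 (1.5 equiv), pyridine (4 equiv), CH2Cl2, 0 → 20 °C
Reagents that add atoms: none
Why: Dehydration of a tertiary benzylic alcohol through its chlorosulfite with pyridine-assisted loss of a C2 hydrogen; the trimethoxyphenyl group supports ionisation at C3 and the conjugated 4-pyranone is the only and a strongly favoured elimination product.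

Step 5
Reactants: 7 5,7-dimethoxy-3-(2,4,5-trimethoxyphenyl)-4H-chromen-4-one
Product: 9 5-hydroxy-7-methoxy-3-(2,4,5-trimethoxyphenyl)-4H-chromen-4-one, via aryloxydichloroborane 8 (not isolated)
Conditions: BCl3 (1 M in CH2Cl2, 2 equiv), CH2Cl2, −78 → 0 °C; then H2O
Reagents that add atoms: none
Why: Chelation-controlled Lewis acid ether cleavage; BCl3 bridges the C4 carbonyl oxygen and the peri 5-methoxy oxygen in a six-membered chelate, so chloride should remove only that methyl group at low temperature.

Step 6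
Reactants: 9 5-hydroxy-7-methoxy-3-(2,4,5-trimethoxyphenyl)-4H-chromen-4-one
Product: 11 5,8-dihydroxy-7-methoxy-3-(2,4,5-trimethoxyphenyl)-4H-chromen-4-one, via potassium 8-sulfate ester 10 (not isolated)
Conditions: K2S2O8 (1.2 equiv), aq. KOH, pyridine, 0 → 20 °C; then conc. HCl, 80 °C, argon
Reagents that add atoms: potassium peroxodisulfate (K2S2O8), [K+].[K+].[O-]S(=O)(=O)OOS(=O)(=O)[O-]
Why: Elbs persulfate oxidation; the 5-phenolate attacks the peroxide oxygen through its para carbon C8, the only para position, and the aryl sulfate is then hydrolysed by acid, as is known for 5-hydroxychromones.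

Step 7
Reactants: 11 5,8-dihydroxy-7-methoxy-3-(2,4,5-trimethoxyphenyl)-4H-chromen-4-one
Product: 12 5-hydroxy-7-methoxy-8-(methoxymethoxy)-3-(2,4,5-trimethoxyphenyl)-4H-chromen-4-one
Conditions: MOMCl (1.1 equiv), iPr2NEt (1.5 equiv), CH2Cl2, 0 °C, argon
Reagents that add atoms: chloromethyl methyl ether (MOMCl), COCCl
Why: Selective O-alkylation (acetal protection); the 5-hydroxyl is tied up in the hydrogen bond to the C4 carbonyl and is much less nucleophilic, so the free 8-hydroxyl should react first.

Step 8
Reactants: 12 5-hydroxy-7-methoxy-8-(methoxymethoxy)-3-(2,4,5-trimethoxyphenyl)-4H-chromen-4-one; 13 allyl bromide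
Product: 14 7-methoxy-8-(methoxymethoxy)-5-(prop-2-en-1-yloxy)-3-(2,4,5-trimethoxyphenyl)-4H-chromen-4-one
Conditions: allyl bromide (3 equiv), K2CO3 (3 equiv), DMF, 60 °C
Reagents that add atoms: none
Why: Williamson ether synthesis; excess base and gentle heating overcome the chelation of the 5-hydroxyl, and the MOM acetal is stable to base.

Step 9
Reactants: 14 7-methoxy-8-(methoxymethoxy)-5-(prop-2-en-1-yloxy)-3-(2,4,5-trimethoxyphenyl)-4H-chromen-4-one
Product: 16 5-hydroxy-7-methoxy-8-(methoxymethoxy)-6-(prop-2-en-1-yl)-3-(2,4,5-trimethoxyphenyl)-4H-chromen-4-one, via C6-allyl cyclohexadienone 15 (not isolated)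
Conditions: N,N-diethylaniline, 200 °C, sealed tube, argon
Reagents that add atoms: none
Why: Aromatic Claisen rearrangement ([3,3] shift); C6 is the only ortho carbon that carries hydrogen (the other is the ring fusion C4a) and the para carbon C8 is blocked, so the dienone can only tautomerise to the 6-allyl phenol.

Step 10
Reactants: 16 5-hydroxy-7-methoxy-8-(methoxymethoxy)-6-(prop-2-en-1-yl)-3-(2,4,5-trimethoxyphenyl)-4H-chromen-4-one; 17 2-methyl-2-butene
Product: 18 5-hydroxy-7-methoxy-8-(methoxymethoxy)-6-(3-methylbut-2-en-1-yl)-3-(2,4,5-trimethoxyphenyl)-4H-chromen-4-one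
Conditions: second-generation Grubbs catalyst (H2IMes)(PCy3)Cl2Ru=CHPh (5 mol %), 2-methyl-2-butene/CH2Cl2, 40 °C, sealed tube
Reagents that add atoms: none
Why: Olefin cross-metathesis; the large excess of 2-methyl-2-butene transfers its isopropylidene unit to the terminal olefin with loss of propene, and the chelated phenol is tolerated by the ruthenium carbene.

Step 11
Reactants: 18 5-hydroxy-7-methoxy-8-(methoxymethoxy)-6-(3-methylbut-2-en-1-yl)-3-(2,4,5-trimethoxyphenyl)-4H-chromen-4-one
Product: 19 5,8-dihydroxy-7-methoxy-6-(3-methylbut-2-en-1-yl)-3-(2,4,5-trimethoxyphenyl)-4H-chromen-4-one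
Conditions: HCl (3 M aq.), MeOH, 40 °C, argon
Reagents that add atoms: none
Why: Acid-catalysed acetal methanolysis of the MOM ether; dilute acid at mild temperature should spare the prenyl olefin and the aryl methyl ethers, and the absence of base and air protects the hydroquinone.

**Compound list**

1 | 1-(2,4,5-trimethoxyphenyl)ethanone | CC(=O)c1cc(OC)c(OC)cc1OC | starting material
2 | 2-bromo-1-(2,4,5-trimethoxyphenyl)ethanone | BrCC(=O)c1cc(OC)c(OC)cc1OC | intermediate
3 | 2-hydroxy-4,6-dimethoxybenzaldehyde | COc1cc(O)c(C=O)c(OC)c1 | starting material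
4 | 2,4-dimethoxy-6-[2-oxo-2-(2,4,5-trimethoxyphenyl)ethoxy]benzaldehyde | COc1cc(OC)c(C=O)c(OCC(=O)c2cc(OC)c(OC)cc2OC)c1 | intermediate
5 | racemic 3-hydroxy-5,7-dimethoxy-3-(2,4,5-trimethoxyphenyl)chroman-4-one | COc1cc(OC)c2c(c1)OCC(O)(c1cc(OC)c(OC)cc1OC)C2=O | intermediate
6 | racemic 5,7-dimethoxy-4-oxo-3-(2,4,5-trimethoxyphenyl)chroman-3-yl chlorosulfite | COc1cc(OC)c2c(c1)OCC(OS(=O)Cl)(c1cc(OC)c(OC)cc1OC)C2=O | intermediate
7 | 5,7-dimethoxy-3-(2,4,5-trimethoxyphenyl)-4H-chromen-4-one | COc1cc(OC)c2c(c1)occ(-c1cc(OC)c(OC)cc1OC)c2=O | intermediate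
8 | 5-(dichloroboranyloxy)-7-methoxy-3-(2,4,5-trimethoxyphenyl)-4H-chromen-4-one | COc1cc(OB(Cl)Cl)c2c(c1)occ(-c1cc(OC)c(OC)cc1OC)c2=O | intermediate
9 | 5-hydroxy-7-methoxy-3-(2,4,5-trimethoxyphenyl)-4H-chromen-4-one | COc1cc(O)c2c(c1)occ(-c1cc(OC)c(OC)cc1OC)c2=O | intermediate
10 | potassium 5-hydroxy-7-methoxy-4-oxo-3-(2,4,5-trimethoxyphenyl)-4H-chromen-8-yl sulfate | COc1cc(O)c2c(c1OS(=O)(=O)[O-])occ(-c1cc(OC)c(OC)cc1OC)c2=O.[K+] | intermediate
11 | 5,8-dihydroxy-7-methoxy-3-(2,4,5-trimethoxyphenyl)-4H-chromen-4-one | COc1cc(O)c2c(c1O)occ(-c1cc(OC)c(OC)cc1OC)c2=O | intermediate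
12 | 5-hydroxy-7-methoxy-8-(methoxymethoxy)-3-(2,4,5-trimethoxyphenyl)-4H-chromen-4-one | COCOc1c(OC)cc(O)c2c1occ(-c1cc(OC)c(OC)cc1OC)c2=O | intermediate
13 | allyl bromide | C=CCBr | starting material
14 | 7-methoxy-8-(methoxymethoxy)-5-(prop-2-en-1-yloxy)-3-(2,4,5-trimethoxyphenyl)-4H-chromen-4-one | COCOc1c(OC)cc(OCC=C)c2c1occ(-c1cc(OC)c(OC)cc1OC)c2=O | intermediate
15 | racemic 7-methoxy-8-(methoxymethoxy)-6-(prop-2-en-1-yl)-3-(2,4,5-trimethoxyphenyl)-4H-chromene-4,5(6H)-dione | C=CCC1C(=O)C2=C(OC=C(c3cc(OC)c(OC)cc3OC)C2=O)C(OCOC)=C1OC | intermediate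
16 | 5-hydroxy-7-methoxy-8-(methoxymethoxy)-6-(prop-2-en-1-yl)-3-(2,4,5-trimethoxyphenyl)-4H-chromen-4-one | COCOc1c(OC)c(CC=C)c(O)c2c1occ(-c1cc(OC)c(OC)cc1OC)c2=O | intermediate
17 | 2-methyl-2-butene | CC=C(C)C | starting material
18 | 5-hydroxy-7-methoxy-8-(methoxymethoxy)-6-(3-methylbut-2-en-1-yl)-3-(2,4,5-trimethoxyphenyl)-4H-chromen-4-one | COCOc1c(OC)c(CC=C(C)C)c(O)c2c1occ(-c1cc(OC)c(OC)cc1OC)c2=O | intermediate
19 | 5,8-dihydroxy-7-methoxy-6-(3-methylbut-2-en-1-yl)-3-(2,4,5-trimethoxyphenyl)-4H-chromen-4-one | COc1cc(OC)c(-c2coc3c(O)c(OC)c(CC=C(C)C)c(O)c3c2=O)cc1OC | target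

**Step count and risks**

Total step count: 11. Longest linear sequence: 11 steps (compound 1 to compound 19); compounds 3, 13 and 17 enter as purchased materials.

Steps most likely to fail:

1. Step 6 (persulfate hydroxylation). Hydroxide may attack C2 and open the pyranone ring, the chelated and deactivated phenolate may react only partly with persulfate, and the hydroquinone formed may be oxidised further in the alkaline medium. The fallback sets out from compound 7 and installs the C8 oxygen by halogenation and boron chemistry. Iodination with N-iodosuccinimide and CF3CO2H in MeCN should occur at C8, the ring A carbon flanked by O1 and the 7-methoxy group and para to the 5-methoxy group, to give 8-iodo-5,7-dimethoxy-3-(2,4,5-trimethoxyphenyl)-4H-chromen-4-one F1. Miyaura borylation (bis(pinacolato)diboron, Pd(dppf)Cl2, KOAc, dioxane, 90 °C) would give 5,7-dimethoxy-8-(4,4,5,5-tetramethyl-1,3,2-dioxaborolan-2-yl)-3-(2,4,5-trimethoxyphenyl)-4H-chromen-4-one F2. Oxidation with NaBO3·4H2O in THF/H2O at 20 °C would give 8-hydroxy-5,7-dimethoxy-3-(2,4,5-trimethoxyphenyl)-4H-chromen-4-one F3. BCl3 (CH2Cl2, −78 → 0 °C) would then cleave the chelated 5-methyl ether, and the route is rejoined at compound 11; compound 9 is bypassed.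

2. Step 3 (carbene-catalysed benzoin closure). The carbene may add slowly to the doubly ortho-substituted, electron-rich aldehyde and the enaminol may attack the deactivated ortho-methoxy aryl ketone sluggishly, so that base-induced aldol closure of the phenacyl methylene and decomposition take over. The fallback sets out from compound 1 and builds the isoflavone by the deoxybenzoin route, closing ring C through C2 instead of C3–C4. Willgerodt–Kindler reaction (S8, morpholine, 130 °C) would give 1-(morpholin-4-yl)-2-(2,4,5-trimethoxyphenyl)ethanethione F4, and hydrolysis (aq. NaOH, EtOH, reflux; then HCl) would give 2,4,5-trimethoxyphenylacetic acid F5. Friedel–Crafts acylation of purchased 3,5-dimethoxyphenol ortho to its hydroxyl (BF3·Et2O, 85 °C) would give 1-(2-hydroxy-4,6-dimethoxyphenyl)-2-(2,4,5-trimethoxyphenyl)ethanone F6. One-carbon annulation with DMF, MsCl and BF3·Et2O at 70 °C, in which the formamide carbon becomes C2, returns to the route at compound 7; compounds 4 and 5 are bypassed.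

3. Step 9 (Claisen shift). At 200 °C the allyl ether may fragment back to the phenol, the MOM acetal may be lost, and the ortho-allyl phenol may cyclise onto its own olefin. The fallback sets out from compound 12 and brings in the allyl group by cross-coupling. Iodination at C6, the only unsubstituted ring A carbon and ortho to the 5-hydroxyl (benzyltrimethylammonium dichloroiodate, CaCO3, CH2Cl2/MeOH, 20 °C), would give 5-hydroxy-6-iodo-7-methoxy-8-(methoxymethoxy)-3-(2,4,5-trimethoxyphenyl)-4H-chromen-4-one F7. Stille coupling with allyltributylstannane (Pd(PPh3)4, DMF, 90 °C) comes back to the route at compound 16; steps 8 and 9 are bypassed.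

**Further compounds**

F1 | step 6 | 8-iodo-5,7-dimethoxy-3-(2,4,5-trimethoxyphenyl)-4H-chromen-4-one | COc1cc(OC)c2c(c1I)occ(-c1cc(OC)c(OC)cc1OC)c2=O
F2 | step 6 | 5,7-dimethoxy-8-(4,4,5,5-tetramethyl-1,3,2-dioxaborolan-2-yl)-3-(2,4,5-trimethoxyphenyl)-4H-chromen-4-one | COc1cc(OC)c2c(c1B1OC(C)(C)C(C)(C)O1)occ(-c1cc(OC)c(OC)cc1OC)c2=O
F3 | step 6 | 8-hydroxy-5,7-dimethoxy-3-(2,4,5-trimethoxyphenyl)-4H-chromen-4-one | COc1cc(OC)c2c(c1O)occ(-c1cc(OC)c(OC)cc1OC)c2=O
F4 | step 3 | 1-(morpholin-4-yl)-2-(2,4,5-trimethoxyphenyl)ethanethione | S=C(Cc1cc(OC)c(OC)cc1OC)N1CCOCC1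
F5 | step 3 | 2,4,5-trimethoxyphenylacetic acid | OC(=O)Cc1cc(OC)c(OC)cc1OC
F6 | step 3 | 1-(2-hydroxy-4,6-dimethoxyphenyl)-2-(2,4,5-trimethoxyphenyl)ethanone | COc1cc(O)c(C(=O)Cc2cc(OC)c(OC)cc2OC)c(OC)c1
F7 | step 9 | 5-hydroxy-6-iodo-7-methoxy-8-(methoxymethoxy)-3-(2,4,5-trimethoxyphenyl)-4H-chromen-4-one | COCOc1c(OC)c(I)c(O)c2c1occ(-c1cc(OC)c(OC)cc1OC)c2=O
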